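**Strategy.** Both aryl–CH2 bonds are disconnected, which leads back to 2,6-dibromophenol 1, formaldehyde 2 (the methylene carbon) and 2-bromophenol 3. The feature exploited is that the CH2 carbon sits on C4, para to OH, of both phenol rings. In the dibromo ring, C2 and C6 carry Br, so C4 is the one carbon of that ring that can still react. In one flask the sodium salt of 1 is para-hydroxymethylated with 2 as the limiting component. Excess 3 and strong acid then ionise the benzylic alcohol, and C4 of 3 captures the cation. Both skeletal bonds form in one operation; no ring closes and no stereocentre arises. The precursors are three purchased compounds.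

Key step: step 1

Remark on the chemistry: the target has no stereocentre and no hindered axis, so it is achiral. The request for a single enantiomer is met by the compound itself, and no step needs stereocontrol. The structures of 1, 2, 3 and the target are mutually consistent (1 + 2 + 3 − H2O = C13H9Br3O2) and need no correction.

Step 1
Reactants: 1 2,6-dibromophenol; 2 formaldehyde (charged as paraformaldehyde); 3 2-bromophenol
Product: 6 2-bromo-4-(3,5-dibromo-4-hydroxybenzyl)phenol, via 3,5-dibromo-4-hydroxybenzyl alcohol 4 (not isolated), via 2,6-dibromo-4-methylidenecyclohexa-2,5-dienone 5 (not isolated)
Conditions: i) 1 (1.2 equiv), (CH2O)n (1.0 equiv), NaOH (1.25 equiv), H2O (ca. 2 M), 50–55 °C, N2, until 2 is no longer detectable; ii) same flask, 0 °C: 3 (8 equiv), then MeSO3H (10 equiv) dropwise, 0 → 45 °C; steam distillation (recovers 3 and surplus 1), then crystallisation (toluene/heptane) or chromatography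
Reagents that add atoms: none
Why: Stage i is a Lederer–Manasse hydroxymethylation: the phenoxide of 1 adds through C4 to 2, and because C2 and C6 bear Br only one CH2OH can enter, which gives 4 as its sodium salt. Since 2 is the limiting, methanol-free component and its absence is checked before the switch, 3 should find no one-carbon electrophile of its own. Stage ii is the acid-catalysed hydroxybenzylation of a phenol known from novolac and bisphenol F chemistry (a Friedel–Crafts alkylation): protonated 4 loses water to give 5 in its O-protonated form, the 3,5-dibromo-4-hydroxybenzyl cation, which is attacked by C4 of 3 and rearomatises to 6. Cross- over homo-coupling is needed and is secured by the substrates, as 3 bears one deactivating Br instead of two, is present in large excess and is in the flask before the acid, so that surplus 1, alcohol 4 and product 6 should compete poorly. Para over ortho attack on 3 is needed as well and rests on the para preference of OH-directed benzylation, the crowding of C6 next to the hydroxyl group and the low temperature, any ortho-linked isomer being left in the mother liquor. No ring is closed and no stereocentre is made; the C–Br bonds and free phenols should tolerate both media, and MeSO3H avoids the chloromethyl ethers that HCl forms with traces of 2 and the ring sulfonation that concentrated H2SO4 can cause.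

**Compound list**
1 | 2,6-dibromophenol | Oc1c(Br)cccc1Br | starting material
2 | formaldehyde (charged as paraformaldehyde) | C=O | starting material
3 | 2-bromophenol | Oc1ccccc1Br | starting material
4 | 3,5-dibromo-4-hydroxybenzyl alcohol, i.e. 2,6-dibromo-4-(hydroxymethyl)phenol (present first as its sodium phenoxide) | OCc1cc(Br)c(O)c(Br)c1 | intermediate
5 | 2,6-dibromo-4-methylidenecyclohexa-2,5-dien-1-one (para-quinone methide, reacting as its O-protonated form, the 3,5-dibromo-4-hydroxybenzyl cation) | C=C1C=C(Br)C(=O)C(Br)=C1 | intermediate
6 | 2-bromo-4-(3,5-dibromo-4-hydroxybenzyl)phenol (achiral) | Oc1ccc(Cc2cc(Br)c(O)c(Br)c2)cc1Br | target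

**Total step count:** 1. **Longest linear sequence:** 1.

**Most likely failures.** The route has a single step, so all three entries concern step 1. They are three separate processes, listed with the most likely first, and each has its own fallback.

1. Step 1, capture stage: poor positional selectivity. The cation may attack 3 through the ortho carbon C6 as well as through C4, and the two isomers may then co-crystallise so that purification fails.
This fallback sets out from 3 and comes back at 6. It replaces the benzylation with an acylation, which is strongly para-directed on an anisole and stops after one substitution. Compound 3 is O-methylated (MeI, K2CO3, acetone) to 2-bromoanisole F1. Purchased 3,5-dibromo-4-methoxybenzoic acid F2 is converted with SOCl2 (cat. DMF) into 3,5-dibromo-4-methoxybenzoyl chloride F3. Friedel–Crafts acylation of F1 with F3 (AlCl3, CH2Cl2, 0 °C) should give (3-bromo-4-methoxyphenyl)(3,5-dibromo-4-methoxyphenyl)methanone F4. Ionic hydrogenation (Et3SiH, CF3CO2H, CH2Cl2) removes the carbonyl oxygen to give 1,3-dibromo-5-(3-bromo-4-methoxybenzyl)-2-methoxybenzene F5. BBr3 (CH2Cl2, −78 °C → rt) then cleaves both methyl ethers to 6.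

2. Step 1, hydroxymethylation stage: sluggish addition. The dibromophenoxide is strongly stabilised and weakly nucleophilic, so 2 may survive into the acid stage and couple 3 with itself.
This fallback sets out from 1 and comes back at 4. The one-carbon unit is installed at the aldehyde oxidation level by a Duff formylation (hexamethylenetetramine, CF3CO2H, reflux, then aq. HCl). This is a reaction known for 2,6-dihalophenols, and it gives 3,5-dibromo-4-hydroxybenzaldehyde F6, which can also be purchased. NaBH4 (THF/MeOH, 0 °C, careful neutralisation) reduces it to 4. Compound 4 is isolated and crystallised, so it is free of 1 and 2, and it then enters the acid stage of step 1 together with 3.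

3. Step 1, capture stage: capture by the wrong nucleophile. The cation may be taken by surplus dibromophenol, by the oxygen of un-ionised benzylic alcohol, or by the monobromo ring of product already formed. The results would be homo-coupling, etherification and repeated benzylation, all made worse by slow ionisation in water-rich acid.
This fallback sets out from 4 and comes back at 6. Compound 4 is isolated from stage i by acidification to about pH 5, or made as in the preceding fallback. It is converted with HBr in AcOH (rt) into crystalline 2,6-dibromo-4-(bromomethyl)phenol F7. This discrete benzylic halide is added slowly, as the limiting reagent, to excess 3 and catalytic ZnCl2 in 1,2-dichloroethane at 40 °C. The result is an anhydrous Lewis-acid Friedel–Crafts benzylation in which 1, 4 and water are all absent. The stationary concentration of the electrophile also stays low.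

**Further compounds**
F1 | step 1 | 2-bromoanisole | COc1ccccc1Br
F2 | step 1 | 3,5-dibromo-4-methoxybenzoic acid | COc1c(Br)cc(cc1Br)C(=O)O
F3 | step 1 | 3,5-dibromo-4-methoxybenzoyl chloride | COc1c(Br)cc(cc1Br)C(=O)Cl
F4 | step 1 | (3-bromo-4-methoxyphenyl)(3,5-dibromo-4-methoxyphenyl)methanone | COc1ccc(cc1Br)C(=O)c1cc(Br)c(OC)c(Br)c1
F5 | step 1 | 1,3-dibromo-5-(3-bromo-4-methoxybenzyl)-2-methoxybenzene | COc1ccc(Cc2cc(Br)c(OC)c(Br)c2)cc1Br
F6 | step 1 | 3,5-dibromo-4-hydroxybenzaldehyde | O=Cc1cc(Br)c(O)c(Br)c1
F7 | step 1 | 2,6-dibromo-4-(bromomethyl)phenol | BrCc1cc(Br)c(O)c(Br)c1
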